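The target is methyl 8β-acetoxy-5α-hydroperoxy-3β-isobutyryloxyeudesma-4(15),11(13)-dien-12-oate. The decalin is disconnected across ring A into two three-carbon units: the oxygenated allyl unit C3–C4(C15)–C5 and the enal-derived unit C10–C1–C2. In one operation an α-methoxyallylphosphonate anion (C3–C5) adds through C5 to the quaternary-to-be C10 of a tethered β-methyl enal, closing ring B, and then olefinates the C2 aldehyde through C3, closing ring A (formal [3+3] bicyclisation). The acyclic precursor already carries the C7 acrylate and C8 acetate stereocentres, set by an asymmetric allylboration. Acid converts the dienol ether into the Δ4-3-ketone; reduction, acylation and a singlet-oxygen ene reaction finish the synthesis.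

Key step: step 12

Remark: eudesmane numbering is used (ring A: C1–C5, C10; ring B: C5–C10; C14 on C10; C15 on C4; C11–C13 on C7; side chain β at C7), and the facial sense of the catalyst in step 5 is assumed to follow the usual model for phosphoric acid catalysed allylborations.

Step 1
Reactants: 1 3-[(tert-butyldimethylsilyl)oxy]propanal; 2 methyl acrylate
Product: 3 methyl 5-[(tert-butyldimethylsilyl)oxy]-3-hydroxy-2-methylidenepentanoate (racemic)
Conditions: DABCO (0.5 equiv), neat methyl acrylate, rt
Reagents that add atoms: none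
Why: Morita–Baylis–Hillman reaction, in which the ammonium enolate formed from DABCO and the acrylate adds to the aldehyde; the racemic carbinol centre is erased in step 3.

Step 2
Reactants: 3 methyl 5-[(tert-butyldimethylsilyl)oxy]-3-hydroxy-2-methylidenepentanoate
Product: 4 methyl 3-acetoxy-5-[(tert-butyldimethylsilyl)oxy]-2-methylidenepentanoate (racemic)
Conditions: Ac2O, DMAP (cat.), Et3N, CH2Cl2, 0 °C
Reagents that add atoms: acetic anhydride, CC(=O)OC(C)=O
Why: DMAP-catalysed acetylation turns the allylic hydroxyl into the leaving group needed for the allylic substitution.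

Step 3
Reactants: 4 methyl 3-acetoxy-5-[(tert-butyldimethylsilyl)oxy]-2-methylidenepentanoate
Product: 5 methyl (E)-5-[(tert-butyldimethylsilyl)oxy]-2-[(4,4,5,5-tetramethyl-1,3,2-dioxaborolan-2-yl)methyl]pent-2-enoate
Conditions: B2pin2, Pd2(dba)3 (2.5 mol%), toluene, 50 °C
Reagents that add atoms: bis(pinacolato)diboron, CC1(C)OB(OC1(C)C)B1OC(C)(C)C(C)(C)O1
Why: Palladium-catalysed SN2′ borylation of a Morita–Baylis–Hillman acetate (zerovalent palladium ionises the acetate, boron is delivered to the CH2 terminus) should give the trisubstituted allylboronate with the chain cis to CH2B and trans to the ester, the favoured geometry.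

Step 4
Reactants: 6 3-methylbut-3-en-1-ol
Product: 7 3-methylbut-3-enal
Conditions: Dess–Martin periodinane, pyridine, CH2Cl2, 0 °C; used at once as a cold solution
Reagents that add atoms: none
Why: Dess–Martin oxidation under buffered conditions should give the β,γ-unsaturated aldehyde without shifting the double bond into conjugation.

Step 5
Reactants: 5 methyl (E)-5-[(tert-butyldimethylsilyl)oxy]-2-[(4,4,5,5-tetramethyl-1,3,2-dioxaborolan-2-yl)methyl]pent-2-enoate; 7 3-methylbut-3-enal
Product: 8 methyl (3R,4R)-3-{2-[(tert-butyldimethylsilyl)oxy]ethyl}-4-hydroxy-6-methyl-2-methylidenehept-6-enoate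
Conditions: (S)-TRIP (5 mol%), 4 Å molecular sieves, toluene, −30 °C; aqueous NaHCO3 work-up
Reagents that add atoms: none
Why: Chiral phosphoric acid catalysed allylboration through a closed chair transition state, in which the boronate geometry (chain cis to CH2B) gives the syn C7/C8 pair and the catalyst directs attack to the Si face of the aldehyde, setting both stereocentres.

Step 6
Reactants: 8 methyl (3R,4R)-3-{2-[(tert-butyldimethylsilyl)oxy]ethyl}-4-hydroxy-6-methyl-2-methylidenehept-6-enoate
Product: 9 methyl (3R,4R)-4-acetoxy-3-{2-[(tert-butyldimethylsilyl)oxy]ethyl}-6-methyl-2-methylidenehept-6-enoate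
Conditions: Ac2O, DMAP (cat.), pyridine, CH2Cl2, 0 °C
Reagents that add atoms: acetic anhydride, CC(=O)OC(C)=O
Why: Prompt acetylation installs the C8 acetate of the target and prevents lactonisation of the γ-hydroxy ester.

Step 7
Reactants: 9 methyl (3R,4R)-4-acetoxy-3-{2-[(tert-butyldimethylsilyl)oxy]ethyl}-6-methyl-2-methylidenehept-6-enoate
Product: 10 methyl (3R,4R)-4-acetoxy-3-(2-hydroxyethyl)-6-methyl-2-methylidenehept-6-enoate
Conditions: HF·pyridine, pyridine, THF, 0 °C to rt
Reagents that add atoms: none
Why: Buffered HF·pyridine cleaves the primary silyl ether and should leave the esters and alkenes untouched.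

Step 8
Reactants: 10 methyl (3R,4R)-4-acetoxy-3-(2-hydroxyethyl)-6-methyl-2-methylidenehept-6-enoate
Product: 12 methyl (3R,4R)-4-acetoxy-6-methyl-3-[(E)-3-methyl-4-oxobut-2-en-1-yl]-2-methylidenehept-6-enoate, via aldehyde 11 (not isolated)
Conditions: Dess–Martin periodinane, pyridine, CH2Cl2, 0 °C; then 2-(triphenylphosphoranylidene)propanal, toluene, 80 °C
Reagents that add atoms: 2-(triphenylphosphoranylidene)propanal, CC(C=O)=P(c1ccccc1)(c1ccccc1)c1ccccc1
Why: Dess–Martin oxidation followed in the same flask by a Wittig reaction with the stabilised formyl ylide should give the (E)-2-methyl enal that supplies C3, C4 and C15.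

Step 9
Reactants: 12 methyl (3R,4R)-4-acetoxy-6-methyl-3-[(E)-3-methyl-4-oxobut-2-en-1-yl]-2-methylidenehept-6-enoate
Product: 13 methyl (3R,4R)-4-acetoxy-3-[(E)-4-(diphenoxyphosphoryl)-4-hydroxy-3-methylbut-2-en-1-yl]-6-methyl-2-methylidenehept-6-enoate (both epimers at the carbinol carbon)
Conditions: diphenyl phosphite (1.1 equiv), Et3N (0.2 equiv), CH2Cl2, 0 °C
Reagents that add atoms: diphenyl phosphite, O=[PH](Oc1ccccc1)Oc1ccccc1
Why: Pudovik reaction, a base-catalysed 1,2-addition of the H-phosphonate to the aldehyde carbonyl that fixes phosphorus at C3 without regiochemical ambiguity; the new centre is of no consequence because C3 becomes sp2 later.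

Step 10
Reactants: 13 methyl (3R,4R)-4-acetoxy-3-[(E)-4-(diphenoxyphosphoryl)-4-hydroxy-3-methylbut-2-en-1-yl]-6-methyl-2-methylidenehept-6-enoate
Product: 14 methyl (3R,4R)-4-acetoxy-3-[(E)-4-(diphenoxyphosphoryl)-4-methoxy-3-methylbut-2-en-1-yl]-6-methyl-2-methylidenehept-6-enoate
Conditions: Ag2O, MeI, 4 Å molecular sieves, MeCN, rt, dark
Reagents that add atoms: iodomethane, CI
Why: Silver oxide mediated O-methylation of the fairly acidic α-hydroxyphosphonate under non-basic conditions should avoid phospha-Brook rearrangement, and a methyl ether cannot migrate in the later olefination.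

Step 11
Reactants: 14 methyl (3R,4R)-4-acetoxy-3-[(E)-4-(diphenoxyphosphoryl)-4-methoxy-3-methylbut-2-en-1-yl]-6-methyl-2-methylidenehept-6-enoate
Product: 15 methyl (3R,4R,6E)-4-acetoxy-3-[(E)-4-(diphenoxyphosphoryl)-4-methoxy-3-methylbut-2-en-1-yl]-6-methyl-2-methylidene-8-oxooct-6-enoate
Conditions: crotonaldehyde (5 equiv), second-generation Hoveyda–Grubbs catalyst (5 mol%), CH2Cl2, 40 °C
Reagents that add atoms: crotonaldehyde, C/C=C/C=O
Why: Olefin cross-metathesis of the 1,1-disubstituted terminal alkene with the enal partner adds C1 and C2 as the β-methyl enal, while the α-branched acrylate and the trisubstituted alkene should stay out of the reaction.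

Step 12
Reactants: 15 methyl (3R,4R,6E)-4-acetoxy-3-[(E)-4-(diphenoxyphosphoryl)-4-methoxy-3-methylbut-2-en-1-yl]-6-methyl-2-methylidene-8-oxooct-6-enoate
Product: 18 methyl 8β-acetoxy-3-oxoeudesma-4,11(13)-dien-12-oate, via Michael adduct 16 (not isolated), via dienol ether 17 (not isolated)
Conditions: KN(SiMe3)2 (1.05 equiv), 18-crown-6, THF (0.002 M), −78 to 0 °C; then 1 M aqueous HCl, THF, 0 °C to rt
Reagents that add atoms: water, O
Why: Proposed new method: deprotonation at C3 gives the α-methoxyallylphosphonate anion, whose γ-carbon C5 adds to C10 of the tethered β,β-disubstituted enal (6-exo-trig conjugate addition, ring B, quaternary C10); proton transfer from C5–H to the aldehyde enolate, shuttled by the silylamine, regenerates the allyl anion, which adds through C3 to the C2 aldehyde and expels diphenyl phosphate (six-membered intramolecular Horner–Wadsworth–Emmons closure, ring A), and acid hydrolyses the resulting 3-methoxy-2,4-diene to the Δ4-3-ketone. The closest known reaction types are the cyclohexadiene annulation of allylic phosphorus ylides and 4-phosphonocrotonates with enones (conjugate addition, then intramolecular olefination), the γ-1,4-addition of allylic phosphonate anions to enones, and enol ether synthesis from α-alkoxy phosphonates. C10 is the only new stereocentre that persists: a chair transition state with the C7 side chain equatorial, the C8 acetate axial and the enal arm pseudo-equatorial should place the C10 methyl axial, cis to the acetate. The step needs γ-attack before α-attack, which ring size secures because α-attack on C10 or direct olefination would close eight- and ten-membered rings, and attack of C5 on the acrylate would be 5-endo-trig. The diphenyl phosphonate (lower pKa, fast elimination), one equivalent of base and high dilution are chosen so that the phosphonate rather than the enal γ-position or the acetate carries the anion.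

Step 13
Reactants: 18 methyl 8β-acetoxy-3-oxoeudesma-4,11(13)-dien-12-oate
Product: 19 methyl 8β-acetoxy-3β-hydroxyeudesma-4,11(13)-dien-12-oate
Conditions: NaBH4, CeCl3·7H2O, MeOH, −78 to −20 °C
Reagents that add atoms: none
Why: Luche reduction, in which 1,2-hydride delivery to the enone from the α face, anti to the axial C10 methyl, should give the pseudo-equatorial 3β-alcohol while the esters are not reduced.

Step 14
Reactants: 19 methyl 8β-acetoxy-3β-hydroxyeudesma-4,11(13)-dien-12-oate
Product: 20 methyl 8β-acetoxy-3β-isobutyryloxyeudesma-4,11(13)-dien-12-oate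
Conditions: isobutyric anhydride, DMAP (cat.), Et3N, CH2Cl2, 0 °C to rt
Reagents that add atoms: isobutyric anhydride, CC(C)C(=O)OC(=O)C(C)C
Why: DMAP-catalysed acylation of the secondary allylic alcohol installs the C3 ester with retention.

Step 15
Reactants: 20 methyl 8β-acetoxy-3β-isobutyryloxyeudesma-4,11(13)-dien-12-oate
Product: 21 methyl 8β-acetoxy-5α-hydroperoxy-3β-isobutyryloxyeudesma-4(15),11(13)-dien-12-oate
Conditions: O2, tetraphenylporphyrin (cat.), visible light, CH2Cl2, 0 °C
Reagents that add atoms: dioxygen, O=O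
Why: Schenck ene reaction, in which singlet oxygen should attack the tetrasubstituted C4=C5 alkene at C5 from the α face (anti to the C10 methyl and the 3β-ester) and abstract a C15 hydrogen, giving the tertiary 5α-hydroperoxide and the exocyclic methylene while the electron-poor acrylate stays inert.

Compound list
1 | 3-[(tert-butyldimethylsilyl)oxy]propanal | O=CCCO[Si](C)(C)C(C)(C)C | starting material
2 | methyl acrylate | C=CC(=O)OC | starting material
3 | methyl 5-[(tert-butyldimethylsilyl)oxy]-3-hydroxy-2-methylidenepentanoate (racemic) | C=C(C(=O)OC)C(O)CCO[Si](C)(C)C(C)(C)C | intermediate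
4 | methyl 3-acetoxy-5-[(tert-butyldimethylsilyl)oxy]-2-methylidenepentanoate (racemic) | C=C(C(=O)OC)C(OC(C)=O)CCO[Si](C)(C)C(C)(C)C | intermediate
5 | methyl (E)-5-[(tert-butyldimethylsilyl)oxy]-2-[(4,4,5,5-tetramethyl-1,3,2-dioxaborolan-2-yl)methyl]pent-2-enoate | COC(=O)/C(CB1OC(C)(C)C(C)(C)O1)=C/CCO[Si](C)(C)C(C)(C)C | intermediate
6 | 3-methylbut-3-en-1-ol | C=C(C)CCO | starting material
7 | 3-methylbut-3-enal | C=C(C)CC=O | intermediate
8 | methyl (3R,4R)-3-{2-[(tert-butyldimethylsilyl)oxy]ethyl}-4-hydroxy-6-methyl-2-methylidenehept-6-enoate | C=C(C(=O)OC)[C@@H](CCO[Si](C)(C)C(C)(C)C)[C@H](O)CC(C)=C | intermediate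
9 | methyl (3R,4R)-4-acetoxy-3-{2-[(tert-butyldimethylsilyl)oxy]ethyl}-6-methyl-2-methylidenehept-6-enoate | C=C(C(=O)OC)[C@@H](CCO[Si](C)(C)C(C)(C)C)[C@H](OC(C)=O)CC(C)=C | intermediate
10 | methyl (3R,4R)-4-acetoxy-3-(2-hydroxyethyl)-6-methyl-2-methylidenehept-6-enoate | C=C(C(=O)OC)[C@@H](CCO)[C@H](OC(C)=O)CC(C)=C | intermediate
11 | methyl (3R,4R)-4-acetoxy-6-methyl-2-methylidene-3-(2-oxoethyl)hept-6-enoate | C=C(C(=O)OC)[C@@H](CC=O)[C@H](OC(C)=O)CC(C)=C | intermediate
12 | methyl (3R,4R)-4-acetoxy-6-methyl-3-[(E)-3-methyl-4-oxobut-2-en-1-yl]-2-methylidenehept-6-enoate | C=C(C(=O)OC)[C@@H](C/C=C(\C)C=O)[C@H](OC(C)=O)CC(C)=C | intermediate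
13 | methyl (3R,4R)-4-acetoxy-3-[(E)-4-(diphenoxyphosphoryl)-4-hydroxy-3-methylbut-2-en-1-yl]-6-methyl-2-methylidenehept-6-enoate (epimers at the carbinol carbon) | C=C(C(=O)OC)[C@@H](C/C=C(\C)C(O)P(=O)(Oc1ccccc1)Oc1ccccc1)[C@H](OC(C)=O)CC(C)=C | intermediate
14 | methyl (3R,4R)-4-acetoxy-3-[(E)-4-(diphenoxyphosphoryl)-4-methoxy-3-methylbut-2-en-1-yl]-6-methyl-2-methylidenehept-6-enoate | C=C(C(=O)OC)[C@@H](C/C=C(\C)C(OC)P(=O)(Oc1ccccc1)Oc1ccccc1)[C@H](OC(C)=O)CC(C)=C | intermediate
15 | methyl (3R,4R,6E)-4-acetoxy-3-[(E)-4-(diphenoxyphosphoryl)-4-methoxy-3-methylbut-2-en-1-yl]-6-methyl-2-methylidene-8-oxooct-6-enoate | C=C(C(=O)OC)[C@@H](C/C=C(\C)C(OC)P(=O)(Oc1ccccc1)Oc1ccccc1)[C@H](OC(C)=O)C/C(C)=C/C=O | intermediate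
16 | methyl 8β-acetoxy-3-(diphenoxyphosphoryl)-3-methoxy-2-oxo-2,3-secoeudesma-3,11(13)-dien-12-oate (ring B closed, 10β-methyl, C5 epimers) | C=C(C(=O)OC)[C@H]1CC(C(C)=C(OC)P(=O)(Oc2ccccc2)Oc2ccccc2)[C@](C)(CC=O)C[C@H]1OC(C)=O | intermediate
17 | methyl 8β-acetoxy-3-methoxyeudesma-2,4,11(13)-trien-12-oate | C=C(C(=O)OC)[C@H]1CC2=C(C)C(OC)=CC[C@]2(C)C[C@H]1OC(C)=O | intermediate
18 | methyl 8β-acetoxy-3-oxoeudesma-4,11(13)-dien-12-oate | C=C(C(=O)OC)[C@H]1CC2=C(C)C(=O)CC[C@]2(C)C[C@H]1OC(C)=O | intermediate
19 | methyl 8β-acetoxy-3β-hydroxyeudesma-4,11(13)-dien-12-oate | C=C(C(=O)OC)[C@H]1CC2=C(C)[C@@H](O)CC[C@]2(C)C[C@H]1OC(C)=O | intermediate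
20 | methyl 8β-acetoxy-3β-isobutyryloxyeudesma-4,11(13)-dien-12-oate | C=C(C(=O)OC)[C@H]1CC2=C(C)[C@@H](OC(=O)C(C)C)CC[C@]2(C)C[C@H]1OC(C)=O | intermediate
21 | methyl 8β-acetoxy-5α-hydroperoxy-3β-isobutyryloxyeudesma-4(15),11(13)-dien-12-oate | C=C(C(=O)OC)[C@H]1C[C@@]2(OO)C(=C)[C@@H](OC(=O)C(C)C)CC[C@]2(C)C[C@H]1OC(C)=O | target

Total step count: 15. Longest linear sequence: 14 steps (steps 1–3 and 5–15; step 4 is a one-step branch).

Steps most likely to fail

1. Step 12 (Proposed new method). After the conjugate addition the phosphonate carbanion may not be regenerated, because proton transfer from C5–H to the aldehyde enolate is uphill, so the sequence may stall at the Michael adduct; the base may also deprotonate the enal γ-position. The fallback sets out from enal 12 and uses the phosphonium ylide version of the annulation, where that proton transfer is downhill. Acetalisation (HC(OMe)3, PPTS, MeOH) should give the dimethyl acetal F1. PPh3 and TMSOTf in CH2Cl2 at −78 °C (kinetic capture of the oxocarbenium ion at C3) should give the (1-methoxyallyl)triphenylphosphonium triflate F2. Cross-metathesis with crotonaldehyde as in step 11 should give the enal phosphonium salt F3. NaN(SiMe3)2 (1 equiv, THF, −78 °C to rt) then generates the allylic ylide, which should undergo the known conjugate addition, proton transfer and intramolecular Wittig sequence. The fallback returns to the route at dienol ether 17, which aqueous HCl converts into 18.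

2. Step 11. Cross-metathesis onto a 1,1-disubstituted alkene with an electron-poor partner may be slow, with catalyst decay and self-metathesis of the aldehyde winning. The fallback sets out from 14 and builds the enal at the alcohol oxidation level. Cross-metathesis with the electron-rich partner (Z)-1,4-bis[(tert-butyldimethylsilyl)oxy]but-2-ene should give the allylic silyl ether F4. HF·pyridine should give the allylic alcohol F5. MnO2 in CH2Cl2 oxidises only the allylic alcohol and returns to the route at 15.

3. Step 15. Hydrogen abstraction may occur at C6 instead of C15 (giving the 4-hydroperoxy-5-ene), or oxygen may attack the β face. The fallback sets out from 20 and replaces the ene reaction by an epoxide route. mCPBA (NaHCO3, CH2Cl2, 0 °C) should epoxidise the electron-rich C4=C5 bond from the α face to the 4α,5α-epoxide F6. TMSOTf and DBU (toluene, −78 to 0 °C) should open it by removal of a C15 proton to the 5α-trimethylsilyloxy-4(15)-ene F7. Ethereal H2O2 with catalytic acid (perhydrolysis through the tertiary allylic cation, capture trans to the C10 methyl) should give target 21.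

Further compounds
F1 | step 12 | methyl (3R,4R)-4-acetoxy-3-[(E)-4,4-dimethoxy-3-methylbut-2-en-1-yl]-6-methyl-2-methylidenehept-6-enoate | C=C(C(=O)OC)[C@@H](C/C=C(\C)C(OC)OC)[C@H](OC(C)=O)CC(C)=C
F2 | step 12 | [(E)-1-methoxy-2-methyl-4-substituted-but-2-en-1-yl]triphenylphosphonium triflate derived from F1 | C=C(C(=O)OC)[C@@H](C/C=C(\C)C(OC)[P+](c1ccccc1)(c1ccccc1)c1ccccc1)[C@H](OC(C)=O)CC(C)=C.[O-]S(=O)(=O)C(F)(F)F
F3 | step 12 | enal phosphonium triflate (F2 after cross-metathesis with crotonaldehyde) | C=C(C(=O)OC)[C@@H](C/C=C(\C)C(OC)[P+](c1ccccc1)(c1ccccc1)c1ccccc1)[C@H](OC(C)=O)C/C(C)=C/C=O.[O-]S(=O)(=O)C(F)(F)F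
F4 | step 11 | methyl (3R,4R,6E)-4-acetoxy-8-[(tert-butyldimethylsilyl)oxy]-3-[(E)-4-(diphenoxyphosphoryl)-4-methoxy-3-methylbut-2-en-1-yl]-6-methyl-2-methylideneoct-6-enoate | C=C(C(=O)OC)[C@@H](C/C=C(\C)C(OC)P(=O)(Oc1ccccc1)Oc1ccccc1)[C@H](OC(C)=O)C/C(C)=C/CO[Si](C)(C)C(C)(C)C
F5 | step 11 | methyl (3R,4R,6E)-4-acetoxy-3-[(E)-4-(diphenoxyphosphoryl)-4-methoxy-3-methylbut-2-en-1-yl]-8-hydroxy-6-methyl-2-methylideneoct-6-enoate | C=C(C(=O)OC)[C@@H](C/C=C(\C)C(OC)P(=O)(Oc1ccccc1)Oc1ccccc1)[C@H](OC(C)=O)C/C(C)=C/CO
F6 | step 15 | methyl 8β-acetoxy-4α,5α-epoxy-3β-isobutyryloxyeudesm-11(13)-en-12-oate | C=C(C(=O)OC)[C@H]1C[C@@]2(O3)[C@@]3(C)[C@@H](OC(=O)C(C)C)CC[C@]2(C)C[C@H]1OC(C)=O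
F7 | step 15 | methyl 8β-acetoxy-3β-isobutyryloxy-5α-(trimethylsilyloxy)eudesma-4(15),11(13)-dien-12-oate | C=C(C(=O)OC)[C@H]1C[C@@]2(O[Si](C)(C)C)C(=C)[C@@H](OC(=O)C(C)C)CC[C@]2(C)C[C@H]1OC(C)=O
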